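The numbers of this flask were drawn at random within sensible limits.

Leftover impurity is the thread here: find how much nucleophile to charge so that the asked part of the electrophile has reacted by the end of the run.

    crystals ⇌ acid set free, rate k1*(cs1 - [acid set free]) while solid is left; crystals form when [acid set free] > cs1 (cs1 = 0.17 mM, k1 = 0.24 /s)
    electrophile + nucleophile → acid set free + product (k2 = 200 /M/s)
    nucleophile + acid set free ⇌ protonated nucleophile, settled at all times (K3 = 1.5 × 10⁵ /M)
    nucleophile + protic impurity → quenched reagent (k4 = 66 /M/s)

electrophile 2.0 mM; protic impurity 0.600 mM; time 3.0 min

- the equivalents of nucleophile at which the part of the electrophile that has reacted at 3.0 min is just 95 %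

- amounts and yields of acid set free count crystals too
- given per volume of solution although it is solid: crystals
- the amount of nucleophile is what is sought; it is there from the start
- run time (flask): 3.0 min

Start from what seems not to fit. By its step with the impurity alone, the other concentrations as charged, the nucleophile has a half-life of 0.29 min, short against the run of 3.0 min, yet some impurity outlasts the point where 95 % of the electrophile has reacted.

To clear this up, divide the rate of impurity loss by the rate of electrophile loss. Free nucleophile stands in both, so it cancels, and time goes with it. The fraction of impurity left equals the fraction of electrophile left raised to the power 0.330, the selectivity factor. At the start the electrophile takes nucleophile 10.1 times as fast as the impurity does. At 95 %, 0.223 mM of impurity remains and 0.377 mM has gone. Call this the impurity toll, the nucleophile lost to impurity by the time a given part of the electrophile has reacted.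

Now add up the cost. Each electrophile turned uses one nucleophile, so the need lies above 1.14 equiv. The acid set free can hold a second nucleophile, but above 0.17 mM it can leave as crystals, and that is less than the 1.90 mM of acid made, so I estimate the need below 2.09 equiv, the cost with a second nucleophile held for each. My reckoning stops here.

The forecast says 1.72 equiv, holding that “the impurity takes about 0.35–0.4 mM more”. My toll stands inside that range.

The simulation gives 1.68 equiv. In that flask, 89.6 % of the electrophile has reacted at 1.50 min. Put that part into the toll: it gives 0.315 mM, which is 83.7 % of the toll at 95 %. The flask shows 84 % of the impurity step's turnover up to 3.0 min behind it at 1.50 min.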